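**Retrosynthetic overview**
1. Target 33 ⇐ bis-TES ether 32 ⇐ last ring closure at C8–C9–C10: intramolecular Pd-catalysed carbonylative B-alkyl Suzuki coupling of seco iodo-triene 29 with CO (CO becomes C9).
2. 29 ⇐ C1=C2 by aldol condensation of ketone 25 (C10–C14, C1, iPr) with epoxy aldehyde 14 (C2–C8, C18, C19).
3. 14 ⇐ Sharpless epoxidation of Z-allylic alcohol 12 ⇐ Negishi coupling of (Z)-3-iodobut-2-en-1-ol 3 with the zinc reagent from 9 (Z-alkenyltin from trans-hydrostannation).
4. 25 ⇐ Brown Z-crotylboration of 3-methylbut-2-enal (sets C12/C13), selective ozonolysis, isobutyl Grignard addition, oxidation.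
5. Ring order: oxirane first (step 7), 14-membered carbocycle last (step 16).

Assumption: atom labels follow cembrane numbering (C1 bears isopropyl, C3/C4 the epoxide, C9 and C14 the ketones, C19 the CH2OH); the SMILES is read as 3S,4R (cis-epoxide), 12R,13S, 1E, 7Z.

**Route**

Step 1
Reactants: 1 but-2-yn-1-ol
Product: 3 (Z)-3-iodobut-2-en-1-ol, via cyclic alkenylaluminate 2 (not isolated)
Conditions: Red-Al, THF, 0 °C to rt; then I2, −78 to 0 °C
Reagents that add atoms: iodine, II
Why: Hydroxyl-directed trans-hydroalumination of the propargylic alcohol puts aluminium on the distal carbon in a five-membered alkoxyaluminate, and iodinolysis with retention gives the Z iodide (I cis to CH2OH) that later fixes the cis relationship at C3/C4.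

Step 2
Reactants: 4 4-bromobut-1-yne; 5 formaldehyde (as paraformaldehyde)
Product: 7 5-bromopent-2-yn-1-ol, via lithium acetylide 6 (not isolated)
Conditions: n-BuLi, THF, −78 °C; (CH2O)n, −78 to 0 °C; H2O
Reagents that add atoms: none
Why: Acetylide hydroxymethylation, in which deprotonation of the terminal alkyne at −78 °C is much faster than any reaction at the primary bromide, installs C19 as a free propargylic alcohol.

Step 3
Reactants: 7 5-bromopent-2-yn-1-ol
Product: 8 (Z)-5-bromo-2-(tributylstannyl)pent-2-en-1-ol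
Conditions: [Cp*RuCl]4 (2.5 mol%), Bu3SnH, CH2Cl2, rt
Reagents that add atoms: tributyltin hydride, CCCC[SnH](CCCC)CCCC
Why: Ruthenium-catalysed trans-hydrostannation, steered by hydrogen bonding of the propargylic OH to Ru–Cl, delivers tin to the proximal alkyne carbon with anti H/Sn addition, so the C6 chain ends up cis to tin (the C7=C8 geometry of the target).

Step 4
Reactants: 8 (Z)-5-bromo-2-(tributylstannyl)pent-2-en-1-ol
Product: 9 (Z)-[5-bromo-1-(triethylsilyloxy)pent-2-en-2-yl]tributylstannane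
Conditions: TESCl, imidazole, CH2Cl2, 0 °C
Reagents that add atoms: chlorotriethylsilane, CC[Si](Cl)(CC)CC
Why: Standard silylation of the primary alcohol gives a TES ether that tolerates the zinc, titanium, enolate and borane chemistry and is removed by buffered fluoride at the end.

Step 5
Reactants: 9 (Z)-[5-bromo-1-(triethylsilyloxy)pent-2-en-2-yl]tributylstannane; 3 (Z)-3-iodobut-2-en-1-ol
Product: 11 (2Z,6Z)-3-methyl-7-(tributylstannyl)-8-(triethylsilyloxy)octa-2,6-dien-1-ol, via alkylzinc bromide 10 (not isolated)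
Conditions: Zn dust, LiCl, THF, 50 °C; then 3, Pd(OAc)2 (2 mol%), SPhos (4 mol%), THF, 25 °C
Reagents that add atoms: none
Why: LiCl-promoted zinc insertion into the primary bromide followed by Negishi sp3–sp2 coupling with retention at the Z iodide forms C4–C5 and the nerol-type Z-trisubstituted allylic alcohol, the alkylzinc transmetalating far faster than the hindered alkenylstannane.

Step 6
Reactants: 11 (2Z,6Z)-3-methyl-7-(tributylstannyl)-8-(triethylsilyloxy)octa-2,6-dien-1-ol
Product: 12 (2Z,6Z)-7-iodo-3-methyl-8-(triethylsilyloxy)octa-2,6-dien-1-ol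
Conditions: I2, CH2Cl2, 0 °C
Reagents that add atoms: iodine, II
Why: Iododestannylation proceeds with retention at the alkenyl carbon and is much faster than any reaction of iodine with the other alkene.

Step 7
Reactants: 12 (2Z,6Z)-7-iodo-3-methyl-8-(triethylsilyloxy)octa-2,6-dien-1-ol
Product: 13 {(2S,3R)-3-[(Z)-4-iodo-5-(triethylsilyloxy)pent-3-en-1-yl]-3-methyloxiran-2-yl}methanol
Conditions: Ti(OiPr)4 (10 mol%), L-(+)-diethyl tartrate (12 mol%), t-BuOOH, 4 Å MS, CH2Cl2, −20 °C
Reagents that add atoms: tert-butyl hydroperoxide, CC(C)(C)OO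
Why: Sharpless asymmetric epoxidation of a Z-3,3-disubstituted allylic alcohol with L-(+)-DET gives the (2S,3R) cis-epoxide (C3 S and C4 R of the target), while the iodoalkene, which has no free allylic OH, is untouched.

Step 8
Reactants: 13 {(2S,3R)-3-[(Z)-4-iodo-5-(triethylsilyloxy)pent-3-en-1-yl]-3-methyloxiran-2-yl}methanol
Product: 14 (2R,3R)-3-[(Z)-4-iodo-5-(triethylsilyloxy)pent-3-en-1-yl]-3-methyloxirane-2-carbaldehyde
Conditions: Dess–Martin periodinane, pyridine, CH2Cl2, 0 °C
Reagents that add atoms: none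
Why: Buffered Dess–Martin oxidation gives the α,β-epoxy aldehyde without epoxide opening (the descriptor at the former C2 changes only through CIP priorities), and it is used directly.

Step 9
Reactants: 15 cis-but-2-ene; 16 3-methylbut-2-enal
Product: 19 (3R,4S)-3,6-dimethylhepta-1,5-dien-4-ol, via (Z)-crotylpotassium 17 (not isolated), via (Z)-crotyldiisopinocampheylborane 18 (not isolated)
Conditions: KOt-Bu, n-BuLi, THF, −78 to −45 °C; (−)-Ipc2BOMe [from (+)-α-pinene], −78 °C; BF3·OEt2; then 16, −78 °C; NaOH, H2O2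
Reagents that add atoms: none
Why: Brown asymmetric crotylboration, in which the Z-crotylborane reacts through a closed chair transition state to give the syn product and the (+)-α-pinene-derived Ipc groups direct attack to the Si face of the aldehyde, sets C12 (R) and C13 (S).

Step 10
Reactants: 19 (3R,4S)-3,6-dimethylhepta-1,5-dien-4-ol
Product: 20 triethyl{[(3R,4S)-3,6-dimethylhepta-1,5-dien-4-yl]oxy}silane
Conditions: TESCl, imidazole, DMF, rt
Reagents that add atoms: chlorotriethylsilane, CC[Si](Cl)(CC)CC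
Why: Silylation protects the C13 hydroxyl through the oxidative and basic steps, and the group is removed together with the C19 TES ether at the end.

Step 11
Reactants: 20 triethyl{[(3R,4S)-3,6-dimethylhepta-1,5-dien-4-yl]oxy}silane
Product: 22 (2S,3R)-3-methyl-2-(triethylsilyloxy)pent-4-enal, via secondary ozonide 21 (not isolated)
Conditions: O3 (ca. 1 equiv, Sudan III end-point), CH2Cl2, −78 °C; then PPh3, −78 °C to rt
Reagents that add atoms: ozone, [O-][O+]=O
Why: Chemoselective ozonolysis works because the electron-rich trisubstituted alkene reacts much faster than the monosubstituted vinyl group, and PPh3 reduces the ozonide to the α-silyloxy aldehyde (C14).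

Step 12
Reactants: 22 (2S,3R)-3-methyl-2-(triethylsilyloxy)pent-4-enal; 23 isobutylmagnesium bromide
Product: 24 (3R,4S)-3,7-dimethyl-4-(triethylsilyloxy)oct-1-en-5-ol (C5 epimers)
Conditions: THF, −78 to 0 °C; H2O
Reagents that add atoms: none
Why: Grignard addition attaches C1 with its isopropyl group, and the new carbinol centre is irrelevant because it is oxidised in the next step.

Step 13
Reactants: 24 (3R,4S)-3,7-dimethyl-4-(triethylsilyloxy)oct-1-en-5-ol (C5 epimers)
Product: 25 (3R,4S)-3,7-dimethyl-4-(triethylsilyloxy)oct-1-en-5-one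
Conditions: Dess–Martin periodinane, pyridine, CH2Cl2, rt
Reagents that add atoms: none
Why: Neutral Dess–Martin oxidation gives the α-silyloxy ketone without epimerising C13.

Step 14
Reactants: 25 (3R,4S)-3,7-dimethyl-4-(triethylsilyloxy)oct-1-en-5-one; 14 (2R,3R)-3-[(Z)-4-iodo-5-(triethylsilyloxy)pent-3-en-1-yl]-3-methyloxirane-2-carbaldehyde
Product: 27 (3R,4S)-6-[hydroxy{(2S,3R)-3-[(Z)-4-iodo-5-(triethylsilyloxy)pent-3-en-1-yl]-3-methyloxiran-2-yl}methyl]-3,7-dimethyl-4-(triethylsilyloxy)oct-1-en-5-one (C1/C2 epimers), via lithium enolate 26 (not isolated)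
Conditions: LDA, THF, −78 °C; then 14, −78 °C; H2O
Reagents that add atoms: none
Why: Kinetic deprotonation occurs at the unhindered CH2 (C1) rather than at the silyloxy-bearing methine (C13), and the crossed aldol addition to the epoxy aldehyde forms C1–C2, the two new centres being erased in the next step.

Step 15
Reactants: 27 aldol adduct (C1/C2 epimers)
Product: 29 (3R,4S,6E)-6-({(2S,3R)-3-[(Z)-4-iodo-5-(triethylsilyloxy)pent-3-en-1-yl]-3-methyloxiran-2-yl}methylidene)-3,7-dimethyl-4-(triethylsilyloxy)oct-1-en-5-one, via mesylate 28 (not isolated)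
Conditions: MsCl, Et3N, CH2Cl2, 0 °C; then DBU, 0 °C to rt
Reagents that add atoms: none
Why: Mesylation and E1cB elimination through the enolate (aldol condensation) converge both aldol epimers on the conjugated enone, with the E isomer (acyl trans to the epoxide carbon, isopropyl cis) favoured because the carbonyl stays coplanar only in that geometry.

Step 16
Reactants: 29 seco iodo-enone; 30 carbon monoxide
Product: 32 (1S,2E,5S,6R,10Z,14R)-6,14-dimethyl-3-(propan-2-yl)-5-(triethylsilyloxy)-10-[(triethylsilyloxy)methyl]-15-oxabicyclo[12.1.0]pentadeca-2,10-diene-4,9-dione, via B-alkyl-9-BBN 31 (not isolated)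
Conditions: 9-BBN (1.2 equiv), THF, 0 °C to rt; then slow addition to Pd(PPh3)4 (10 mol%), K3PO4 (3 equiv), CO (1 atm), THF/benzene, 25 °C, 2 mM
Reagents that add atoms: none
Why: Proposed new method: an intramolecular carbonylative B-alkyl Suzuki–Miyaura macrocyclisation, in which 9-BBN hydroborates only the monosubstituted C10=C11 alkene (the hindered C14 ketone and the trisubstituted alkenes react far more slowly), Pd(0) adds to the Z-alkenyl iodide with retention, CO inserts faster than the hindered alkenyl–Pd can transmetalate, and the phosphate-activated primary alkylborate then transfers C10 to the acyl–Pd under high dilution so that reductive elimination closes the 14-membered ring with C9 as the new enone carbonyl and the C7=C8 geometry intact; the closest known reactions are the intermolecular carbonylative coupling of B-alkyl-9-BBN reagents with iodoalkenes and the non-carbonylative B-alkyl Suzuki macrocyclisation, and the hindered trisubstituted vinyl epoxide is expected to outlast a room-temperature Pd(0) coupling because oxidative addition to the C–I bond under CO is much faster than allylic ionisation.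

Step 17
Reactants: 32 macrocyclic bis-TES ether
Product: 33 (1S,2E,5S,6R,10Z,14R)-5-hydroxy-10-(hydroxymethyl)-6,14-dimethyl-3-(propan-2-yl)-15-oxabicyclo[12.1.0]pentadeca-2,10-diene-4,9-dione (CNP0251075.1)
Conditions: HF·pyridine, pyridine, THF, 0 °C
Reagents that add atoms: none
Why: Buffered fluoride desilylation cleaves the primary and the secondary TES ether without opening the vinyl epoxide or epimerising the α-ketol centre.

**Compound list**
1 | but-2-yn-1-ol | CC#CCO | starting material
2 | sodium cyclic alkenylaluminate (2,2-bis(2-methoxyethoxy)-3-methyl-2,5-dihydro-1,2-oxaluminol-2-uide) | CC1=CCO[Al-]1(OCCOC)OCCOC.[Na+] | intermediate (not isolated)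
3 | (Z)-3-iodobut-2-en-1-ol | C/C(I)=C/CO | intermediate
4 | 4-bromobut-1-yne | C#CCCBr | starting material
5 | formaldehyde (used as paraformaldehyde) | C=O | starting material
6 | lithium 4-bromobut-1-yn-1-ide | [Li]C#CCCBr | intermediate (not isolated)
7 | 5-bromopent-2-yn-1-ol | OCC#CCCBr | intermediate
8 | (Z)-5-bromo-2-(tributylstannyl)pent-2-en-1-ol | BrCC/C=C(/CO)[Sn](CCCC)(CCCC)CCCC | intermediate
9 | (Z)-[5-bromo-1-(triethylsilyloxy)pent-2-en-2-yl]tributylstannane | BrCC/C=C(/CO[Si](CC)(CC)CC)[Sn](CCCC)(CCCC)CCCC | intermediate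
10 | (Z)-[4-(tributylstannyl)-5-(triethylsilyloxy)pent-3-en-1-yl]zinc bromide | Br[Zn]CC/C=C(/CO[Si](CC)(CC)CC)[Sn](CCCC)(CCCC)CCCC | intermediate (not isolated)
11 | (2Z,6Z)-3-methyl-7-(tributylstannyl)-8-(triethylsilyloxy)octa-2,6-dien-1-ol | OC/C=C(/C)CC/C=C(/CO[Si](CC)(CC)CC)[Sn](CCCC)(CCCC)CCCC | intermediate
12 | (2Z,6Z)-7-iodo-3-methyl-8-(triethylsilyloxy)octa-2,6-dien-1-ol | OC/C=C(/C)CC/C=C(/CO[Si](CC)(CC)CC)I | intermediate
13 | {(2S,3R)-3-[(Z)-4-iodo-5-(triethylsilyloxy)pent-3-en-1-yl]-3-methyloxiran-2-yl}methanol | OC[C@@H]1O[C@]1(C)CC/C=C(/CO[Si](CC)(CC)CC)I | intermediate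
14 | (2R,3R)-3-[(Z)-4-iodo-5-(triethylsilyloxy)pent-3-en-1-yl]-3-methyloxirane-2-carbaldehyde | O=C[C@@H]1O[C@]1(C)CC/C=C(/CO[Si](CC)(CC)CC)I | intermediate
15 | cis-but-2-ene | C/C=C\C | starting material
16 | 3-methylbut-2-enal | CC(C)=CC=O | starting material
17 | (Z)-crotylpotassium | C/C=C\C[K] | intermediate (not isolated)
18 | (Z)-crotyldiisopinocampheylborane, Ipc groups from (+)-α-pinene | C/C=C\CB([C@@H]1C[C@@H]2C[C@H]([C@H]1C)C2(C)C)[C@@H]1C[C@@H]2C[C@H]([C@H]1C)C2(C)C | intermediate (not isolated)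
19 | (3R,4S)-3,6-dimethylhepta-1,5-dien-4-ol | C=C[C@@H](C)[C@H](O)C=C(C)C | intermediate
20 | triethyl{[(3R,4S)-3,6-dimethylhepta-1,5-dien-4-yl]oxy}silane | C=C[C@@H](C)[C@H](O[Si](CC)(CC)CC)C=C(C)C | intermediate
21 | secondary ozonide of 20 (3,3-dimethyl-1,2,4-trioxolane at the former trisubstituted alkene; ring CH epimers) | C=C[C@@H](C)[C@H](O[Si](CC)(CC)CC)C1OOC(C)(C)O1 | intermediate (not isolated)
22 | (2S,3R)-3-methyl-2-(triethylsilyloxy)pent-4-enal | C=C[C@@H](C)[C@H](O[Si](CC)(CC)CC)C=O | intermediate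
23 | isobutylmagnesium bromide | CC(C)C[Mg]Br | starting material
24 | (3R,4S)-3,7-dimethyl-4-(triethylsilyloxy)oct-1-en-5-ol (C5 epimers) | C=C[C@@H](C)[C@H](O[Si](CC)(CC)CC)C(O)CC(C)C | intermediate
25 | (3R,4S)-3,7-dimethyl-4-(triethylsilyloxy)oct-1-en-5-one | C=C[C@@H](C)[C@H](O[Si](CC)(CC)CC)C(=O)CC(C)C | intermediate
26 | lithium enolate of 25 (enolised towards C6) | C=C[C@@H](C)[C@H](O[Si](CC)(CC)CC)C(O[Li])=CC(C)C | intermediate (not isolated)
27 | (3R,4S)-6-[hydroxy{(2S,3R)-3-[(Z)-4-iodo-5-(triethylsilyloxy)pent-3-en-1-yl]-3-methyloxiran-2-yl}methyl]-3,7-dimethyl-4-(triethylsilyloxy)oct-1-en-5-one (C1/C2 epimers) | C=C[C@@H](C)[C@H](O[Si](CC)(CC)CC)C(=O)C(C(C)C)C(O)[C@@H]1O[C@]1(C)CC/C=C(/CO[Si](CC)(CC)CC)I | intermediate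
28 | methanesulfonate of 27 | C=C[C@@H](C)[C@H](O[Si](CC)(CC)CC)C(=O)C(C(C)C)C(OS(C)(=O)=O)[C@@H]1O[C@]1(C)CC/C=C(/CO[Si](CC)(CC)CC)I | intermediate (not isolated)
29 | (3R,4S,6E)-6-({(2S,3R)-3-[(Z)-4-iodo-5-(triethylsilyloxy)pent-3-en-1-yl]-3-methyloxiran-2-yl}methylidene)-3,7-dimethyl-4-(triethylsilyloxy)oct-1-en-5-one | C=C[C@@H](C)[C@H](O[Si](CC)(CC)CC)C(=O)/C(C(C)C)=C/[C@@H]1O[C@]1(C)CC/C=C(/CO[Si](CC)(CC)CC)I | intermediate
30 | carbon monoxide | [C-]#[O+] | starting material
31 | 9-[(3R,4S,6E)-6-({(2S,3R)-3-[(Z)-4-iodo-5-(triethylsilyloxy)pent-3-en-1-yl]-3-methyloxiran-2-yl}methylidene)-3,7-dimethyl-5-oxo-4-(triethylsilyloxy)octyl]-9-borabicyclo[3.3.1]nonane | B1(CC[C@@H](C)[C@H](O[Si](CC)(CC)CC)C(=O)/C(C(C)C)=C/[C@@H]3O[C@]3(C)CC/C=C(/CO[Si](CC)(CC)CC)I)C2CCCC1CCC2 | intermediate (not isolated)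
32 | (1S,2E,5S,6R,10Z,14R)-6,14-dimethyl-3-(propan-2-yl)-5-(triethylsilyloxy)-10-[(triethylsilyloxy)methyl]-15-oxabicyclo[12.1.0]pentadeca-2,10-diene-4,9-dione | CC(C)/C1=C\[C@@H]2O[C@]2(C)CC/C=C(/CO[Si](CC)(CC)CC)C(=O)CC[C@@H](C)[C@H](O[Si](CC)(CC)CC)C1=O | intermediate
33 | (1S,2E,5S,6R,10Z,14R)-5-hydroxy-10-(hydroxymethyl)-6,14-dimethyl-3-(propan-2-yl)-15-oxabicyclo[12.1.0]pentadeca-2,10-diene-4,9-dione | CC(C)/C1=C\[C@@H]2O[C@]2(C)CC/C=C(/CO)C(=O)CC[C@@H](C)[C@H](O)C1=O | target

**Totals**
Total step count: 17.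
Longest linear sequence: 11 steps (4 → 7 → 8 → 9 → 11 → 12 → 13 → 14 → 27 → 29 → 32 → 33; steps 2–8 and 14–17).

**Three steps most likely to fail**

Step 16 (the proposed macrocyclisation). The risks are reduction of the C14 enone by 9-BBN, Pd(0) ionisation of the γ,δ-epoxy enone, and direct (CO-free) coupling. The fallback uses known chemistry, sets out from 29 and comes back at 32. Rhodium-catalysed linear hydroformylation of the vinyl group [Rh(acac)(CO)2, Xantphos, CO/H2, toluene, 60 °C] gives (4R,5S,7E)-7-({(2S,3R)-3-[(Z)-4-iodo-5-(triethylsilyloxy)pent-3-en-1-yl]-3-methyloxiran-2-yl}methylidene)-4,8-dimethyl-6-oxo-5-(triethylsilyloxy)nonanal F1. A Nozaki–Hiyama–Kishi macrocyclisation (CrCl2, cat. NiCl2, DMSO/THF, high dilution) then joins C8 to C9 and gives the 14-membered allylic alcohol, the 9-hydroxy analogue of 32 (C9 epimers) F2. Dess–Martin oxidation of the C9 carbinol gives 32.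

Step 15 (together with the enolisation in step 14). The risks are E/Z selectivity of the elimination with the α-isopropyl group and base sensitivity of the epoxy enone. The fallback sets out from aldehyde 22 and comes back at 29. Dimethyl (2-methylpropyl)phosphonate F3 is made by Arbuzov reaction of 1-bromo-2-methylpropane with trimethyl phosphite. It is lithiated (n-BuLi, THF, −78 °C) and added to 22 to give dimethyl [(5S,6R)-4-hydroxy-2,6-dimethyl-5-(triethylsilyloxy)oct-7-en-3-yl]phosphonate F4. Dess–Martin oxidation gives dimethyl [(5S,6R)-2,6-dimethyl-4-oxo-5-(triethylsilyloxy)oct-7-en-3-yl]phosphonate F5. A Ba(OH)2-mediated Horner–Wadsworth–Emmons reaction with epoxy aldehyde 14 (wet THF, rt) then gives 29 in one operation. Its E selectivity with the α-isopropyl group is also uncertain, so any Z isomer is separated or equilibrated (cat. I2, light).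

Step 5 (zinc insertion and Negishi coupling next to an alkenylstannane and a free hydroxyl). The risks are sluggish zinc insertion, protonation of the zinc reagent by the free OH, and competing Stille transfer. The fallback sets out from bromide 9 and comes back at 11. Oxygen-directed allylic metalation of 3-methylbut-2-en-1-ol (2 equiv n-BuLi, TMEDA, hexane/Et2O) gives the Z-configured dianion, dilithiated 3-methylbut-2-en-1-ol F6. Its carbon terminus is alkylated by bromide 9 (THF, −78 to 0 °C), which forms the same C4–C5 bond without palladium and gives 11 directly.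

**Further compounds**
F1 | step 16 | (4R,5S,7E)-7-({(2S,3R)-3-[(Z)-4-iodo-5-(triethylsilyloxy)pent-3-en-1-yl]-3-methyloxiran-2-yl}methylidene)-4,8-dimethyl-6-oxo-5-(triethylsilyloxy)nonanal | O=CCC[C@@H](C)[C@H](O[Si](CC)(CC)CC)C(=O)/C(C(C)C)=C/[C@@H]1O[C@]1(C)CC/C=C(/CO[Si](CC)(CC)CC)I
F2 | step 16 | (1S,2E,5S,6R,10Z,14R)-9-hydroxy-6,14-dimethyl-3-(propan-2-yl)-5-(triethylsilyloxy)-10-[(triethylsilyloxy)methyl]-15-oxabicyclo[12.1.0]pentadeca-2,10-dien-4-one (C9 epimers) | CC(C)/C1=C\[C@@H]2O[C@]2(C)CC/C=C(/CO[Si](CC)(CC)CC)C(O)CC[C@@H](C)[C@H](O[Si](CC)(CC)CC)C1=O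
F3 | step 15 | dimethyl (2-methylpropyl)phosphonate | CC(C)CP(=O)(OC)OC
F4 | step 15 | dimethyl [(5S,6R)-4-hydroxy-2,6-dimethyl-5-(triethylsilyloxy)oct-7-en-3-yl]phosphonate (C3/C4 epimers) | C=C[C@@H](C)[C@H](O[Si](CC)(CC)CC)C(O)C(C(C)C)P(=O)(OC)OC
F5 | step 15 | dimethyl [(5S,6R)-2,6-dimethyl-4-oxo-5-(triethylsilyloxy)oct-7-en-3-yl]phosphonate (C3 epimers) | C=C[C@@H](C)[C@H](O[Si](CC)(CC)CC)C(=O)C(C(C)C)P(=O)(OC)OC
F6 | step 5 | dilithiated 3-methylbut-2-en-1-ol (O-lithio and Z-CH2-lithio) | [Li]OC/C=C(/C)C[Li]
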